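**Retrosynthetic overview**

1. Target 23 ⇐ hexa-TIPS ether 22 (global desilylation) ⇐ aryl bromide 18 + styrene 21 (Heck coupling, E-stilbene; no ring formed).
2. 18 ⇐ o-quinone methide 15 (unmasked from sulfone 7) + chiral sulfonium benzylide 16 (from salt 14): an intermolecular Michael addition makes C2–C3, then phenoxide SN2 closure makes the dihydrofuran ring. This is the only ring built on the target; all benzene rings are bought.
3. 7 ⇐ 5-bromosalicylaldehyde 3 + the aryl Grignard from 2, then sulfinate; 14 ⇐ benzyl bromide 11 (from 3,4-dihydroxybenzaldehyde) + (1R,4R,5R)-isothiocineole 13, whose thia-bridged ring is made first, in a side branch, from (R)-limonene and sulfur.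
4. Stereocontrol: sulfide 13 fixes C2 through ylide face selectivity; the trans-selective ring closure relays it to C3.

Assumption: the benzylide from (1R,4R,5R)-13 is taken to attack through the same ylide face as in its aldehyde epoxidations (the sense that gives (R,R)-stilbene oxide), which maps onto (2S) in 18. This sense comes from a steric model and is not confirmed for quinone methides; if a first run shows the opposite, the (1S,4S,5S)-sulfide from (S)-limonene is used and nothing else changes.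

TIPS = triisopropylsilyl.

**Route**

Step 1
Reactants: 1 5-bromobenzene-1,3-diol
Product: 2 1-bromo-3,5-bis(triisopropylsilyloxy)benzene
Conditions: TIPSCl (2.3 equiv), imidazole (5 equiv), DMF, rt
Reagents that add atoms: chlorotriisopropylsilane, CC(C)[Si](Cl)(C(C)C)C(C)C
Why: Standard silyl ether formation (O-silylation) of both phenols; aryl TIPS ethers survive organomagnesium, carbonate base, hot amine/Pd and mild acid, and leave with fluoride at the end.

Step 2
Reactants: 2 1-bromo-3,5-bis(triisopropylsilyloxy)benzene; 3 5-bromo-2-hydroxybenzaldehyde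
Product: 6 racemic 4-bromo-2-{[3,5-bis(triisopropylsilyloxy)phenyl](hydroxy)methyl}phenol, via aryl Grignard reagent 4 (not isolated), via sodium phenolate 5 (not isolated)
Conditions: 2, Mg turnings (I2 cat.), THF, 45 °C; separately 3, NaH (1.0 equiv), THF, 0 °C; add 4 (1.3 equiv) to 5, 0 °C → rt; H2O quench
Reagents that add atoms: none
Why: Grignard addition to the aldehyde, with the phenol deprotonated beforehand so that no organometallic is wasted; the new carbinol centre is racemic and is erased in step 9.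

Step 3
Reactants: 6 racemic 4-bromo-2-{[3,5-bis(triisopropylsilyloxy)phenyl](hydroxy)methyl}phenol
Product: 7 racemic 4-bromo-2-{[3,5-bis(triisopropylsilyloxy)phenyl](4-methylphenylsulfonyl)methyl}phenol
Conditions: p-TolSO2Na (2 equiv), HCO2H, CH2Cl2/H2O, rt
Reagents that add atoms: sodium 4-methylbenzenesulfinate, [Na+].[O-]S(=O)c1ccc(C)cc1
Why: Acid-promoted SN1-type substitution of the o-hydroxybenzhydrol by sulfinate (S-alkylation) gives a bench-stable sulfone that releases the o-quinone methide with mild base.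

Step 4
Reactants: 8 3,4-dihydroxybenzaldehyde
Product: 9 3,4-bis(triisopropylsilyloxy)benzaldehyde
Conditions: TIPSCl (2.4 equiv), imidazole (5 equiv), DMF, rt
Reagents that add atoms: chlorotriisopropylsilane, CC(C)[Si](Cl)(C(C)C)C(C)C
Why: Silyl ether formation protects the catechol against base and oxidation for the rest of the route.

Step 5
Reactants: 9 3,4-bis(triisopropylsilyloxy)benzaldehyde
Product: 10 [3,4-bis(triisopropylsilyloxy)phenyl]methanol
Conditions: NaBH4, MeOH/THF, 0 °C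
Reagents that add atoms: none
Why: Borohydride reduction of an aryl aldehyde is chemoselective and leaves the silyl ethers untouched.

Step 6
Reactants: 10 [3,4-bis(triisopropylsilyloxy)phenyl]methanol
Product: 11 4-(bromomethyl)-1,2-bis(triisopropylsilyloxy)benzene
Conditions: CBr4 (1.3 equiv), PPh3 (1.3 equiv), CH2Cl2, 0 °C; used promptly
Reagents that add atoms: tetrabromomethane, BrC(Br)(Br)Br
Why: The Appel reaction converts the benzylic alcohol to the bromide under neutral conditions that do not touch the silyl ethers.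

Step 7
Reactants: 12 (R)-(+)-limonene
Product: 13 (1R,4R,5R)-4,7,7-trimethyl-6-thiabicyclo[3.2.1]octane ((+)-isothiocineole)
Conditions: S8, γ-terpinene, neat, 110 °C; distillation
Reagents that add atoms: sulfur, S1SSSSSSS1
Why: Radical sulfur transfer/thia-cyclisation across the two alkenes of limonene, with γ-terpinene as hydrogen donor, gives the bridged sulfide in one step; C1 comes from limonene and the other two centres follow from the bridging.

Step 8
Reactants: 11 4-(bromomethyl)-1,2-bis(triisopropylsilyloxy)benzene; 13 (1R,4R,5R)-isothiocineole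
Product: 14 (1R,4R,5R)-6-[3,4-bis(triisopropylsilyloxy)benzyl]-4,7,7-trimethyl-6-thiabicyclo[3.2.1]octan-6-ium trifluoromethanesulfonate (benzyl on the exo lone pair, R at sulfur)
Conditions: 11 (1.5 equiv), LiOSO2CF3 (5 equiv), CH2Cl2/H2O, rt, 24 h
Reagents that add atoms: lithium trifluoromethanesulfonate, [Li+].[O-]S(=O)(=O)C(F)(F)F
Why: S-alkylation (SN2) of the sulfide by the activated benzyl bromide, with counter-ion exchange to the non-nucleophilic triflate; alkylation on the less hindered exo lone pair gives one diastereomer at sulfur.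

Step 9
Reactants: 7 racemic 4-bromo-2-{[3,5-bis(triisopropylsilyloxy)phenyl](4-methylphenylsulfonyl)methyl}phenol; 14 the sulfonium triflate
Product: 18 (2S,3S)-5-bromo-2-[3,4-bis(triisopropylsilyloxy)phenyl]-3-[3,5-bis(triisopropylsilyloxy)phenyl]-2,3-dihydrobenzofuran, via o-quinone methide 15 (not isolated), via sulfonium ylide 16 (not isolated), via betaine 17 (not isolated)
Conditions: 14 (1.2 equiv), Cs2CO3 (3 equiv), CH2Cl2/MeCN 1:1, −20 °C → rt
Reagents that add atoms: none
Why: Michael-initiated ring closure ([4+1] annulation): the ylide adds in a conjugate (Michael) fashion to the exocyclic carbon of the o-quinone methide, rearomatisation making it irreversible, and the phenoxide then displaces the sulfide by 5-exo-tet SN2 with inversion, so the ylide face selected by the bicyclic sulfide sets C2 (S) and the anti addition/trans closure sets C3 (S).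

Step 10
Reactants: 19 3,5-dihydroxybenzaldehyde
Product: 20 3,5-bis(triisopropylsilyloxy)benzaldehyde
Conditions: TIPSCl (2.3 equiv), imidazole (5 equiv), DMF, rt
Reagents that add atoms: chlorotriisopropylsilane, CC(C)[Si](Cl)(C(C)C)C(C)C
Why: Silyl ether formation, giving the same protecting group on all six phenols so that one final operation removes them.

Step 11
Reactants: 20 3,5-bis(triisopropylsilyloxy)benzaldehyde
Product: 21 1-ethenyl-3,5-bis(triisopropylsilyloxy)benzene
Conditions: Ph3PCH3Br (1.5 equiv), KOC(CH3)3 (1.4 equiv), THF, 0 °C → rt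
Reagents that add atoms: methyltriphenylphosphonium bromide, [Br-].C[P+](c1ccccc1)(c1ccccc1)c1ccccc1
Why: Wittig methylenation of a non-enolisable aryl aldehyde is dependable and the preformed ylide leaves the silyl ethers alone.

Step 12
Reactants: 18 the (2S,3S)-5-bromo-dihydrobenzofuran; 21 1-ethenyl-3,5-bis(triisopropylsilyloxy)benzene
Product: 22 (2S,3S)-2-[3,4-bis(triisopropylsilyloxy)phenyl]-3-[3,5-bis(triisopropylsilyloxy)phenyl]-5-{(E)-2-[3,5-bis(triisopropylsilyloxy)phenyl]ethenyl}-2,3-dihydrobenzofuran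
Conditions: 21 (1.5 equiv), Pd2(dba)3 (2.5 mol %), [(t-Bu)3PH]BF4 (10 mol %), Cy2NMe (2 equiv), dioxane, 90 °C
Reagents that add atoms: none
Why: Mizoroki–Heck coupling with a bulky electron-rich phosphine activates the electron-rich aryl bromide and gives the E-stilbene by syn insertion/syn β-hydride elimination; the amine base cannot touch C2 or C3.

Step 13
Reactants: 22 the hexa-TIPS ether
Product: 23 (2S,3S)-2-(3,4-dihydroxyphenyl)-3-(3,5-dihydroxyphenyl)-5-[(E)-2-(3,5-dihydroxyphenyl)ethenyl]-2,3-dihydrobenzofuran (target)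
Conditions: Bu4NF (7 equiv), AcOH (8 equiv), degassed THF, 0 °C → rt, Ar
Reagents that add atoms: none
Why: Fluoride-induced desilylation of aryl silyl ethers, buffered with acetic acid so that no free catecholate or p-phenoxide forms, which avoids air oxidation and retro-oxa-Michael opening at C2; the stilbene and both stereocentres are untouched.

**Compound list**

1 | 5-bromobenzene-1,3-diol | Oc1cc(O)cc(Br)c1 | starting material
2 | 1-bromo-3,5-bis(triisopropylsilyloxy)benzene | Brc1cc(O[Si](C(C)C)(C(C)C)C(C)C)cc(O[Si](C(C)C)(C(C)C)C(C)C)c1 | intermediate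
3 | 5-bromo-2-hydroxybenzaldehyde | O=Cc1cc(Br)ccc1O | starting material
4 | [3,5-bis(triisopropylsilyloxy)phenyl]magnesium bromide | Br[Mg]c1cc(O[Si](C(C)C)(C(C)C)C(C)C)cc(O[Si](C(C)C)(C(C)C)C(C)C)c1 | intermediate
5 | sodium 4-bromo-2-formylphenolate | [Na+].[O-]c1ccc(Br)cc1C=O | intermediate
6 | racemic 4-bromo-2-{[3,5-bis(triisopropylsilyloxy)phenyl](hydroxy)methyl}phenol | OC(c1cc(O[Si](C(C)C)(C(C)C)C(C)C)cc(O[Si](C(C)C)(C(C)C)C(C)C)c1)c1cc(Br)ccc1O | intermediate
7 | racemic 4-bromo-2-{[3,5-bis(triisopropylsilyloxy)phenyl](4-methylphenylsulfonyl)methyl}phenol | Cc1ccc(cc1)S(=O)(=O)C(c1cc(O[Si](C(C)C)(C(C)C)C(C)C)cc(O[Si](C(C)C)(C(C)C)C(C)C)c1)c1cc(Br)ccc1O | intermediate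
8 | 3,4-dihydroxybenzaldehyde | O=Cc1ccc(O)c(O)c1 | starting material
9 | 3,4-bis(triisopropylsilyloxy)benzaldehyde | O=Cc1ccc(O[Si](C(C)C)(C(C)C)C(C)C)c(O[Si](C(C)C)(C(C)C)C(C)C)c1 | intermediate
10 | [3,4-bis(triisopropylsilyloxy)phenyl]methanol | OCc1ccc(O[Si](C(C)C)(C(C)C)C(C)C)c(O[Si](C(C)C)(C(C)C)C(C)C)c1 | intermediate
11 | 4-(bromomethyl)-1,2-bis(triisopropylsilyloxy)benzene | BrCc1ccc(O[Si](C(C)C)(C(C)C)C(C)C)c(O[Si](C(C)C)(C(C)C)C(C)C)c1 | intermediate
12 | (R)-(+)-limonene, (4R)-1-methyl-4-(prop-1-en-2-yl)cyclohexene | CC1=CC[C@@H](CC1)C(C)=C | starting material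
13 | (1R,4R,5R)-4,7,7-trimethyl-6-thiabicyclo[3.2.1]octane, (+)-isothiocineole | C[C@@H]1CC[C@@H]2C[C@H]1SC2(C)C | intermediate
14 | (1R,4R,5R)-6-[3,4-bis(triisopropylsilyloxy)benzyl]-4,7,7-trimethyl-6-thiabicyclo[3.2.1]octan-6-ium trifluoromethanesulfonate, R at sulfur | C[C@@H]1CC[C@@H]2C[C@H]1[S@@+](Cc1ccc(O[Si](C(C)C)(C(C)C)C(C)C)c(O[Si](C(C)C)(C(C)C)C(C)C)c1)C2(C)C.[O-]S(=O)(=O)C(F)(F)F | intermediate
15 | 4-bromo-6-[3,5-bis(triisopropylsilyloxy)benzylidene]cyclohexa-2,4-dien-1-one (o-quinone methide, alkene geometry not defined) | O=C1C=CC(Br)=CC1=Cc1cc(O[Si](C(C)C)(C(C)C)C(C)C)cc(O[Si](C(C)C)(C(C)C)C(C)C)c1 | intermediate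
16 | sulfonium benzylide of 14 (ylide carbon bearing the 3,4-bis(triisopropylsilyloxy)phenyl group) | C[C@@H]1CC[C@@H]2C[C@H]1[S@@+]([CH-]c1ccc(O[Si](C(C)C)(C(C)C)C(C)C)c(O[Si](C(C)C)(C(C)C)C(C)C)c1)C2(C)C | intermediate
17 | betaine: 4-bromo-2-[(1S,2R)-1-[3,5-bis(triisopropylsilyloxy)phenyl]-2-[3,4-bis(triisopropylsilyloxy)phenyl]-2-(isothiocineol-6-ium-6-yl)ethyl]phenolate | C[C@@H]1CC[C@@H]2C[C@H]1[S@@+]([C@@H](c1ccc(O[Si](C(C)C)(C(C)C)C(C)C)c(O[Si](C(C)C)(C(C)C)C(C)C)c1)[C@@H](c1cc(O[Si](C(C)C)(C(C)C)C(C)C)cc(O[Si](C(C)C)(C(C)C)C(C)C)c1)c1cc(Br)ccc1[O-])C2(C)C | intermediate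
18 | (2S,3S)-5-bromo-2-[3,4-bis(triisopropylsilyloxy)phenyl]-3-[3,5-bis(triisopropylsilyloxy)phenyl]-2,3-dihydrobenzofuran (trans) | Brc1ccc2c(c1)[C@H](c1cc(O[Si](C(C)C)(C(C)C)C(C)C)cc(O[Si](C(C)C)(C(C)C)C(C)C)c1)[C@@H](c1ccc(O[Si](C(C)C)(C(C)C)C(C)C)c(O[Si](C(C)C)(C(C)C)C(C)C)c1)O2 | intermediate
19 | 3,5-dihydroxybenzaldehyde | O=Cc1cc(O)cc(O)c1 | starting material
20 | 3,5-bis(triisopropylsilyloxy)benzaldehyde | O=Cc1cc(O[Si](C(C)C)(C(C)C)C(C)C)cc(O[Si](C(C)C)(C(C)C)C(C)C)c1 | intermediate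
21 | 1-ethenyl-3,5-bis(triisopropylsilyloxy)benzene | C=Cc1cc(O[Si](C(C)C)(C(C)C)C(C)C)cc(O[Si](C(C)C)(C(C)C)C(C)C)c1 | intermediate
22 | (2S,3S)-2-[3,4-bis(triisopropylsilyloxy)phenyl]-3-[3,5-bis(triisopropylsilyloxy)phenyl]-5-{(E)-2-[3,5-bis(triisopropylsilyloxy)phenyl]ethenyl}-2,3-dihydrobenzofuran | CC(C)[Si](C(C)C)(C(C)C)Oc1cc(O[Si](C(C)C)(C(C)C)C(C)C)cc(/C=C/c2ccc3c(c2)[C@H](c2cc(O[Si](C(C)C)(C(C)C)C(C)C)cc(O[Si](C(C)C)(C(C)C)C(C)C)c2)[C@@H](c2ccc(O[Si](C(C)C)(C(C)C)C(C)C)c(O[Si](C(C)C)(C(C)C)C(C)C)c2)O3)c1 | intermediate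
23 | (2S,3S)-2-(3,4-dihydroxyphenyl)-3-(3,5-dihydroxyphenyl)-5-[(E)-2-(3,5-dihydroxyphenyl)ethenyl]-2,3-dihydrobenzofuran | Oc1cc(O)cc(/C=C/c2ccc3c(c2)[C@H](c2cc(O)cc(O)c2)[C@@H](c2ccc(O)c(O)c2)O3)c1 | target

**Totals and risks**

Total step count: 13. Longest linear sequence: 7 steps (8 → 9 → 10 → 11 → 14 → 18 → 22 → 23).

The three steps most likely to fail:

Step 9. The trans-selective annulation of sulfur ylides with o-quinone methides is established, but the level and sense of enantiocontrol with a semi-stabilised benzylide is the least precedented point of the route. The liberated sulfinate may also compete for the sulfonium salt. The fallback replaces reagent control by resolution; it sets out from 11 and 7 and comes back at 18. Bromide 11 is quaternised with tetrahydrothiophene (acetone, rt) to 1-[3,4-bis(triisopropylsilyloxy)benzyl]thiolan-1-ium bromide F1. F1 and sulfone 7 with Cs2CO3 in CH2Cl2 give the racemic trans-dihydrobenzofuran, that is 18 together with its mirror image. Preparative chiral SFC on an amylose carbamate phase removes (2R,3R)-5-bromo-2-[3,4-bis(triisopropylsilyloxy)phenyl]-3-[3,5-bis(triisopropylsilyloxy)phenyl]-2,3-dihydrobenzofuran F2 and returns enantiopure 18, which goes on to step 12.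

Step 12. The aryl bromide is electron-rich, and Heck couplings with styrenes can give some 1,1-diarylethene or Z isomer. The fallback fixes the alkene geometry before the coupling; it sets out from 21 and comes back at 22. Cross-metathesis of 21 with vinylboronic acid pinacol ester (second-generation Grubbs catalyst, CH2Cl2, 40 °C) gives (E)-2-{2-[3,5-bis(triisopropylsilyloxy)phenyl]ethenyl}-4,4,5,5-tetramethyl-1,3,2-dioxaborolane F3. Stereoretentive Suzuki–Miyaura coupling of F3 with 18 (Pd(OAc)2, SPhos, K3PO4, toluene/H2O, 60 °C) gives 22.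

Step 13. Six silyl groups have to leave from a hexaphenol that carries an air-sensitive catechol and a p-hydroxybenzylic ether; incomplete cleavage, oxidation, or loss on purification are the dangers. The fallback goes through a stable, purifiable peracetate; it sets out from 22 and comes back at 23. Treatment of 22 with Bu4NF in the presence of Ac2O (THF, 0 °C) traps each phenoxide as it forms and gives (2S,3S)-2-(3,4-diacetoxyphenyl)-3-(3,5-diacetoxyphenyl)-5-[(E)-2-(3,5-diacetoxyphenyl)ethenyl]-2,3-dihydrobenzofuran F4, which is purified on silica. Mild methanolysis (K2CO3 cat., degassed MeOH, 0 °C, then AcOH) releases 23.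

**Further compounds**

F1 | step 9 | 1-[3,4-bis(triisopropylsilyloxy)benzyl]thiolan-1-ium bromide | [Br-].C1CC[S+](C1)Cc1ccc(O[Si](C(C)C)(C(C)C)C(C)C)c(O[Si](C(C)C)(C(C)C)C(C)C)c1
F2 | step 9 | (2R,3R)-5-bromo-2-[3,4-bis(triisopropylsilyloxy)phenyl]-3-[3,5-bis(triisopropylsilyloxy)phenyl]-2,3-dihydrobenzofuran | Brc1ccc2c(c1)[C@@H](c1cc(O[Si](C(C)C)(C(C)C)C(C)C)cc(O[Si](C(C)C)(C(C)C)C(C)C)c1)[C@H](c1ccc(O[Si](C(C)C)(C(C)C)C(C)C)c(O[Si](C(C)C)(C(C)C)C(C)C)c1)O2
F3 | step 12 | (E)-2-{2-[3,5-bis(triisopropylsilyloxy)phenyl]ethenyl}-4,4,5,5-tetramethyl-1,3,2-dioxaborolane | CC1(C)OB(/C=C/c2cc(O[Si](C(C)C)(C(C)C)C(C)C)cc(O[Si](C(C)C)(C(C)C)C(C)C)c2)OC1(C)C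
F4 | step 13 | (2S,3S)-2-(3,4-diacetoxyphenyl)-3-(3,5-diacetoxyphenyl)-5-[(E)-2-(3,5-diacetoxyphenyl)ethenyl]-2,3-dihydrobenzofuran | CC(=O)Oc1cc(OC(C)=O)cc(/C=C/c2ccc3c(c2)[C@H](c2cc(OC(C)=O)cc(OC(C)=O)c2)[C@@H](c2ccc(OC(C)=O)c(OC(C)=O)c2)O3)c1
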